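**Retrosynthetic overview**

- Feature: ring A is a fully substituted phloroglucinol monomethyl ether in which C–OMe lies between the butyryl carbon and the methyl carbon, and the two C–OH flank the bridge-bearing carbon. This is the oxygen pattern of a 4-methoxy-3-methyl-2-pyrone: C-2 becomes C–OH beside C–Me, C-3 is C–Me, C-4 is C–OMe, C-5 is the butyryl carbon, C-6 is the second C–OH. The first carbon of a C-6 ethyl arm becomes the bridge-bearing ring carbon and the second becomes the CH2 bridge.
- Last disconnection: the ring-A C–butyryl bond (Friedel–Crafts at the only free aromatic CH).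
- Key disconnection: the ring-A bond between the bridge-bearing carbon and the C–OH next to C–Me, which leads back to the pyrone lactone (methoxide opening, Claisen recyclization).
- Arm disconnection: the CH2–CH2 bond between pyrone and ring B, from lithiated 4-methoxy-3,6-dimethyl-2-pyrone and a sulfonylmethyl derivative of propionylfilicinic acid (a masked exo-methylene acceptor).
- Ring order: ring B first (dearomatizing gem-dimethylation of phloropropiophenone), the pyrone ring is bought, ring A is formed last.

Key step: step 5

Remark: the target has no stereocentre (the quaternary ring-B carbon carries two methyl groups) and is achiral, so no enantiocontrol is needed. Ring-B compounds are drawn in the enol tautomer of the target SMILES, and species that exist as salts in the flask are listed in the neutral or lithium form shown.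

**Route**

Step 1
Reactants: 1 phloropropiophenone; 2 iodomethane
Product: 3 propionylfilicinic acid (3,5-dihydroxy-6,6-dimethyl-2-propanoylcyclohexa-2,4-dien-1-one)
Conditions: MeI (2.2 equiv), NaOMe (3 equiv), MeOH, 0 °C to rt; then aq. HCl
Reagents that add atoms: iodomethane CI
Why: Twofold phenolate C-methylation of the acylphloroglucinol anion at one ring carbon (the monomethylated carbon stays the most nucleophilic site) dearomatizes the ring to the filicinic acid pattern, the classical route to acylfilicinic acids, and creates no stereocentre.

Step 2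
Reactants: 3 propionylfilicinic acid; 4 formaldehyde; 5 sodium p-toluenesulfinate
Product: 6 3,5-dihydroxy-6,6-dimethyl-4-{[(4-methylphenyl)sulfonyl]methyl}-2-propanoylcyclohexa-2,4-dien-1-one
Conditions: 37% aq. HCHO (3 equiv), p-TolSO2Na (3 equiv), HCO2H, MeOH–H2O, rt
Reagents that add atoms: formaldehyde C=O; sodium p-toluenesulfinate Cc1ccc(cc1)S(=O)[O-].[Na+]
Why: In this Mannich-type three-component sulfonylmethylation the free ring carbon of the cyclic triketone condenses with formaldehyde to the exo-methylene trione, and the excess soft sulfinate should trap it faster than a second molecule of 3 can, giving a stable, storable equivalent of that acceptor.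

Step 3
Reactants: 7 4-hydroxy-3,6-dimethyl-2H-pyran-2-one; 8 dimethyl sulfate
Product: 9 4-methoxy-3,6-dimethyl-2H-pyran-2-one
Conditions: Me2SO4, K2CO3, acetone, reflux
Reagents that add atoms: dimethyl sulfate COS(=O)(=O)OC
Why: O-Methylation of the vinylogous acid with a hard electrophile under carbonate conditions is the standard way to 4-methoxy-2-pyrones and should prevail over 2-O-methylation and over C-3 methylation.

Step 4
Reactants: 9 4-methoxy-3,6-dimethyl-2H-pyran-2-one; 6 sulfone
Product: 12 6-[2-(2,6-dihydroxy-3,3-dimethyl-4-oxo-5-propanoylcyclohexa-1,5-dien-1-yl)ethyl]-4-methoxy-3-methyl-2H-pyran-2-one, via lithiated pyrone 10 (not isolated), via methylene trione enolate 11 (not isolated)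
Conditions: 9 (3.2 equiv), LDA (3.2 equiv), THF, −78 °C; then 6 (1 equiv) in THF, −78 to −20 °C; 1 M HCl
Reagents that add atoms: none
Why: LDA deprotonates the 6-methyl group (vinylogous deprotonation, C-3 being blocked) to dienolate 10, two equivalents of which deprotonate the two enols of 6 so that the dianion ejects sulfinate (E1cB) to the 2-methylene-1,3-dione enolate 11, and a third equivalent adds to the methylene terminus in a vinylogous Michael addition; the sulfone is used instead of a Mannich base because an enolate cannot expel an amide anion under these conditions.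

Step 5
Reactants: 12 pyrone–ring B precursor
Product: 14 4-[(2,6-dihydroxy-4-methoxy-3-methylphenyl)methyl]-3,5-dihydroxy-6,6-dimethyl-2-propanoylcyclohexa-2,4-dien-1-one (desbutyryl aspidin PB), via ring-opened keto ester 13 (not isolated)
Conditions: NaOMe (6 equiv), anhydrous MeOH, Ar, 60 °C; then 1 M HCl, 0 °C
Reagents that add atoms: none
Why: Methoxide adds to the lactone carbonyl (pyrone C-2) and the ring opens with the C-6 enolate as leaving group, giving the (E)-β-methoxy enoate 13 in which the new methyl ester and the ketone-bearing arm are still cis on the tetrasubstituted double bond. The ketone enolate on the ring-B side, a minor tautomer of the resting dienolate, then attacks the ester carbonyl in a 6-(enolendo)-exo-trig Claisen (Dieckmann-type) closure that forms the ring-A bond between the bridge-bearing carbon and the C–OH next to C–Me; loss of methoxide and enolization give the resorcinol. The closest known reactions are the alkoxide cyclization of 5-oxo esters to cyclohexane-1,3-diones and the base-induced recyclization of 4-oxygenated 2-pyrones to phloroglucinols. No stereocentre is formed. The selectivity needed is closure through the arm-side α-carbon: the other, doubly activated α-carbon could only close a four-membered ring, relactonization and methoxy exchange at the enol-ether carbon are degenerate in NaOMe/MeOH, and aromatization to the phenoxide makes the productive path irreversible. Ring B is carried through as its unreactive dianion, and the enol methyl ether of the pyrone becomes the ring-A methoxy group without any differentiation of phenols.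

Step 6
Reactants: 14 desbutyryl aspidin PB; 15 butanoyl chloride
Product: 16 aspidin PB (4-[(3-butanoyl-2,6-dihydroxy-4-methoxy-5-methylphenyl)methyl]-3,5-dihydroxy-6,6-dimethyl-2-propanoylcyclohexa-2,4-dien-1-one)
Conditions: PrCOCl (1.5 equiv), TiCl4 (4 equiv), CH2Cl2, −20 to 0 °C; then aq. HCl
Reagents that add atoms: butanoyl chloride CCCC(=O)Cl
Why: Friedel–Crafts C-acylation at the only unsubstituted ring-A carbon, which is ortho to a titanium phenoxide and para to the other hydroxyl, leaves no regiochemical choice, while ring B has no free carbon and is held as its titanium chelate and the low temperature should spare the methyl ether.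

**Compound list**

1 | phloropropiophenone (1-(2,4,6-trihydroxyphenyl)propan-1-one) | CCC(=O)c1c(O)cc(O)cc1O | starting material
2 | iodomethane | CI | starting material
3 | propionylfilicinic acid (3,5-dihydroxy-6,6-dimethyl-2-propanoylcyclohexa-2,4-dien-1-one) | CCC(=O)C1=C(O)C=C(O)C(C)(C)C1=O | intermediate
4 | formaldehyde | C=O | starting material
5 | sodium p-toluenesulfinate | Cc1ccc(cc1)S(=O)[O-].[Na+] | starting material
6 | 3,5-dihydroxy-6,6-dimethyl-4-{[(4-methylphenyl)sulfonyl]methyl}-2-propanoylcyclohexa-2,4-dien-1-one | CCC(=O)C1=C(O)C(CS(=O)(=O)c2ccc(C)cc2)=C(O)C(C)(C)C1=O | intermediate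
7 | 4-hydroxy-3,6-dimethyl-2H-pyran-2-one | CC1=CC(O)=C(C)C(=O)O1 | starting material
8 | dimethyl sulfate | COS(=O)(=O)OC | starting material
9 | 4-methoxy-3,6-dimethyl-2H-pyran-2-one | COC1=C(C)C(=O)OC(C)=C1 | intermediate
10 | 6-(lithiomethyl)-4-methoxy-3-methyl-2H-pyran-2-one (lithium dienolate of 9) | [Li]CC1=CC(OC)=C(C)C(=O)O1 | intermediate
11 | lithium 4,4-dimethyl-6-methylidene-3,5-dioxo-2-propanoylcyclohex-1-en-1-olate (exo-methylene acceptor) | C=C1C(=O)C(C)(C)C(=O)C(C(=O)CC)=C1O[Li] | intermediate
12 | 6-[2-(2,6-dihydroxy-3,3-dimethyl-4-oxo-5-propanoylcyclohexa-1,5-dien-1-yl)ethyl]-4-methoxy-3-methyl-2H-pyran-2-one | O=C1OC(CCC2=C(O)C(C)(C)C(=O)C(C(=O)CC)=C2O)=CC(OC)=C1C | intermediate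
13 | methyl (2E)-7-(2,6-dihydroxy-3,3-dimethyl-4-oxo-5-propanoylcyclohexa-1,5-dien-1-yl)-3-methoxy-2-methyl-5-oxohept-2-enoate (sodium enolate in the flask) | COC(=O)/C(C)=C(/OC)CC(=O)CCC1=C(O)C(C)(C)C(=O)C(C(=O)CC)=C1O | intermediate
14 | desbutyryl aspidin PB (4-[(2,6-dihydroxy-4-methoxy-3-methylphenyl)methyl]-3,5-dihydroxy-6,6-dimethyl-2-propanoylcyclohexa-2,4-dien-1-one) | COc1cc(O)c(CC2=C(O)C(C)(C)C(=O)C(C(=O)CC)=C2O)c(O)c1C | intermediate
15 | butanoyl chloride | CCCC(=O)Cl | starting material
16 | aspidin PB | CCCC(=O)c1c(O)c(CC2=C(O)C(C)(C)C(=O)C(C(=O)CC)=C2O)c(O)c(C)c1OC | target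

Total steps: 6. Longest linear sequence: 5 steps (steps 1, 2, 4, 5, 6); the pyrone branch (step 3) joins at step 4.

**Steps most likely to fail**

Step 5 (key step). The productive arm-side enolate is only a minor tautomer of the doubly stabilized dienolate, so closure may be slow. Once the product is present as a phenoxide it can expel the ring-B enolate from the benzylic bridge (o-quinone methide formation) and recombine unselectively, scrambling or oligomerizing the methylene bridge. Prolonged heating also risks retro-Claisen loss of the propionyl group. The fallback joins ring B after ring A is built, so that the bridge never meets methoxide. It sets out from 9, which is lithiated to 10 as in step 4 and quenched with N,N-dimethylmethyleneiminium iodide to give 6-[2-(dimethylamino)ethyl]-4-methoxy-3-methyl-2H-pyran-2-one F1. NaOMe in MeOH at reflux should open the lactone to methyl (2E)-7-(dimethylamino)-3-methoxy-2-methyl-5-oxohept-2-enoate F2 (not isolated), which closes by the same Claisen mode to the phenolic Mannich base 2-[(dimethylamino)methyl]-5-methoxy-4-methylbenzene-1,3-diol F3, whose amine is a poor leaving group under base. Heating F3 with propionylfilicinic acid 3 in dioxane should then give 14: the acidic triketone protonates the amine, dimethylamine leaves, and the free ring-B carbon adds to the o-quinone methide. The route is rejoined at 14.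

Step 4. The hard lithium dienolate may act only as a base towards the acidic ring-B enols. The released methylene trione may also be consumed by self-condensation (hetero-Diels–Alder dimerization, oligomerization) or by double alkylation before the dienolate adds, and the lithiated pyrone self-condenses if the mixture must be warmed. The fallback uses a soft, carbonate-level nucleophile instead of an organolithium. It sets out from 9: anion 10, made with 2 equiv of LDA, is acylated with Boc2O to give tert-butyl 2-(4-methoxy-3-methyl-2-oxo-2H-pyran-6-yl)acetate F4. F4 and sulfone 6 with Cs2CO3 in MeCN at rt (sulfinate elimination, then malonate-type Michael addition) should give racemic tert-butyl 3-(2,6-dihydroxy-3,3-dimethyl-4-oxo-5-propanoylcyclohexa-1,5-dien-1-yl)-2-(4-methoxy-3-methyl-2-oxo-2H-pyran-6-yl)propanoate F5. TFA in CH2Cl2 cleaves the tert-butyl ester to 3-(2,6-dihydroxy-3,3-dimethyl-4-oxo-5-propanoylcyclohexa-1,5-dien-1-yl)-2-(4-methoxy-3-methyl-2-oxo-2H-pyran-6-yl)propanoic acid F6, a vinylogous β-keto acid that should lose CO2 on warming in toluene. The route is rejoined at 12.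

Step 6. Acyl transfer may go to oxygen (ring-B enol or ring-A phenol butyrates) instead of carbon. The Lewis acid may cleave the methyl ether that ends up ortho to the new ketone, or acid may cleave the benzylic bridge. The fallback is a Houben–Hoesch acylation, whose nitrilium electrophile cannot acylate oxygen irreversibly and which needs only a weak Lewis acid. It sets out from 14: butyronitrile, ZnCl2 and dry HCl in Et2O at 0 °C should give the ketiminium chloride 1-{2,4-dihydroxy-3-[(2,6-dihydroxy-3,3-dimethyl-4-oxo-5-propanoylcyclohexa-1,5-dien-1-yl)methyl]-6-methoxy-5-methylphenyl}butan-1-iminium chloride F7, which is hydrolysed in warm water to 16.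

**Further compounds**

F1 | step 5 | 6-[2-(dimethylamino)ethyl]-4-methoxy-3-methyl-2H-pyran-2-one | CN(C)CCC1=CC(OC)=C(C)C(=O)O1
F2 | step 5 | methyl (2E)-7-(dimethylamino)-3-methoxy-2-methyl-5-oxohept-2-enoate | COC(=O)/C(C)=C(/OC)CC(=O)CCN(C)C
F3 | step 5 | 2-[(dimethylamino)methyl]-5-methoxy-4-methylbenzene-1,3-diol | CN(C)Cc1c(O)cc(OC)c(C)c1O
F4 | step 4 | tert-butyl 2-(4-methoxy-3-methyl-2-oxo-2H-pyran-6-yl)acetate | CC(C)(C)OC(=O)CC1=CC(OC)=C(C)C(=O)O1
F5 | step 4 | tert-butyl 3-(2,6-dihydroxy-3,3-dimethyl-4-oxo-5-propanoylcyclohexa-1,5-dien-1-yl)-2-(4-methoxy-3-methyl-2-oxo-2H-pyran-6-yl)propanoate (racemic) | CC(C)(C)OC(=O)C(CC1=C(O)C(C)(C)C(=O)C(C(=O)CC)=C1O)C2=CC(OC)=C(C)C(=O)O2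
F6 | step 4 | 3-(2,6-dihydroxy-3,3-dimethyl-4-oxo-5-propanoylcyclohexa-1,5-dien-1-yl)-2-(4-methoxy-3-methyl-2-oxo-2H-pyran-6-yl)propanoic acid (racemic) | OC(=O)C(CC1=C(O)C(C)(C)C(=O)C(C(=O)CC)=C1O)C2=CC(OC)=C(C)C(=O)O2
F7 | step 6 | 1-{2,4-dihydroxy-3-[(2,6-dihydroxy-3,3-dimethyl-4-oxo-5-propanoylcyclohexa-1,5-dien-1-yl)methyl]-6-methoxy-5-methylphenyl}butan-1-iminium chloride | CCCC(=[NH2+])c1c(O)c(CC2=C(O)C(C)(C)C(=O)C(C(=O)CC)=C2O)c(O)c(C)c1OC.[Cl-]
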